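Ring A of unit 4 (the bottom flavan) is cut at C8a–C4a and C5–C6. It is a pentasubstituted phloroglucinol (C8a–O, C4a–C4, C5–O, C6–unit 3, C7–O, C8–H), and this sequence maps atom for atom onto a 2-substituted 3-alkoxycyclobutenone plus an ynol ether, so the 4→6 junction needs no regiocontrol. The precursor is 3-benzyloxy-2-(8-bromo-penta-O-benzylepicatechin-4β-yl)cyclobutenone. Heated with a silyl ynol ether carrying the C4–C3–C2–ring B chain, it forms both bonds and ring A in one operation and leaves only the C8a phenol free for Mitsunobu closure of ring C. The two upper, 3,4-cis-linked units are then attached by aryllithium/flavan-4-one unions.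

Key step: step 15

Remarks on the chemistry
- Units are numbered 1–4 from the top; rings A, B, C are the phloroglucinol, catechol and pyran rings. Units 1, 3 and 4 are (2R,3R) and unit 2 is (2S,3S). The unit 3→unit 4 bond is 3,4-trans, and both upper interflavan bonds are 3,4-cis (ring C all-cis in units 1 and 2). Unit 2 therefore comes from (+)-epicatechin, and each cis bond is made by ketone addition followed by ionic deoxygenation.
- Assumption: (+)-epicatechin and cyclobutane-1,3-dione are taken as purchasable.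
- The ynol ether is carried as its triisopropylsilyl ether, because a benzyl ynol ether is prone to a [3,3] shift to a ketene on mild heating. The benzylic oxygen of the chain is a triethylsilyl ether so that it can be freed while the aryl silyl ether stays. The silyl group is exchanged for benzyl once ring C is closed, so that one hydrogenolysis ends the route.
- The C4 configuration drawn for the 4-hydroxy compounds (4, 6, 36, F7) and the tertiary carbinols (39, 42, F5, F9) is the expected one. These centres are planarised later, so either epimer serves.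

Step 1
Reactants: 1 (−)-epicatechin
Product: 2 5,7,3′,4′-tetra-O-benzyl-(−)-epicatechin
Conditions: BnBr, K2CO3, DMF, 0 °C → rt
Reagents that add atoms: benzyl bromide, BrCc1ccccc1
Why: Williamson etherification with carbonate alkylates only the four phenols and leaves the secondary 3-OH and both stereocentres untouched.

Step 2
Reactants: 2 5,7,3′,4′-tetra-O-benzyl-(−)-epicatechin
Product: 3 3,5,7,3′,4′-penta-O-benzyl-(−)-epicatechin
Conditions: NaH, BnBr, DMF, 0 °C → rt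
Reagents that add atoms: benzyl bromide, BrCc1ccccc1
Why: Williamson benzylation of the alkoxide; with all phenols capped, no ring-opening pathway can epimerise C2.

Step 3
Reactants: 3 3,5,7,3′,4′-penta-O-benzyl-(−)-epicatechin
Product: 4 penta-O-benzylepicatechin-4β-ol (4-OH trans to the 3-benzyloxy group)
Conditions: DDQ, CH2Cl2–H2O, rt
Reagents that add atoms: water, O
Why: Benzylic oxidation by hydride abstraction at C4 (cation stabilised by O5 and O7) followed by water capture, expected anti to the C3 benzyloxy group.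

Step 4
Reactants: 4 penta-O-benzylepicatechin-4β-ol
Product: 5 (2R,3S)-3,5,7-tris(benzyloxy)-2-[3,4-bis(benzyloxy)phenyl]chroman-4-one (2,3-cis)
Conditions: (n-Pr)4N[RuO4] (cat.), NMO, 4 Å MS, CH2Cl2, rt
Reagents that add atoms: none
Why: Ley–Griffith oxidation of the secondary benzylic alcohol under neutral conditions, which do not enolise C3.

Step 5
Reactants: 4 penta-O-benzylepicatechin-4β-ol
Product: 6 8-bromo-penta-O-benzylepicatechin-4β-ol
Conditions: NBS, CH2Cl2, −78 → 0 °C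
Reagents that add atoms: N-bromosuccinimide, O=C1CCC(=O)N1Br
Why: Electrophilic aromatic bromination goes to C8, the more accessible activated position of ring A, because C6 lies between two benzyloxy groups.

Step 6
Reactants: 6 8-bromo-penta-O-benzylepicatechin-4β-ol; 7 cyclobutane-1,3-dione
Product: 8 2-(8-bromo-penta-O-benzylepicatechin-4β-yl)-3-hydroxycyclobut-2-en-1-one
Conditions: BF3·OEt2 (cat.), 4 Å MS, CH2Cl2–THF, −40 → 0 °C, 7 in excess
Reagents that add atoms: none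
Why: Acid ionises the 4-ol to the C4 benzylic cation, which is captured at C2 of the dione enol in a Friedel–Crafts-type alkylation of a 1,3-dicarbonyl; attack anti to the C3 benzyloxy group sets 4β, the C8 bromide blocks self-condensation, and any O-alkylated material re-ionises under the acid.

Step 7
Reactants: 8 2-(8-bromo-penta-O-benzylepicatechin-4β-yl)-3-hydroxycyclobut-2-en-1-one
Product: 9 3-benzyloxy-2-(8-bromo-penta-O-benzylepicatechin-4β-yl)cyclobut-2-en-1-one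
Conditions: BnOH, PPh3, DIAD, THF, 0 °C → rt
Reagents that add atoms: benzyl alcohol, OCc1ccccc1
Why: Mitsunobu O-alkylation of the acidic vinylogous acid; the two oxygens are equivalent, so a single enol ether results, and the bulky C2 substituent disfavours C-alkylation.

Step 8
Reactants: 10 3,4-bis(benzyloxy)benzaldehyde
Product: 11 rac-1-[3,4-bis(benzyloxy)phenyl]prop-2-en-1-ol
Conditions: CH2=CHMgBr, THF, 0 °C
Reagents that add atoms: vinylmagnesium bromide, C=C[Mg]Br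
Why: Grignard addition to the aldehyde gives the racemic aryl vinyl carbinol.

Step 9
Reactants: 11 rac-1-[3,4-bis(benzyloxy)phenyl]prop-2-en-1-ol
Product: 12 (S)-[3,4-bis(benzyloxy)phenyl][(R)-oxiran-2-yl]methanol (erythro)
Conditions: Ti(OiPr)4 (cat.), L-(+)-DIPT, t-BuOOH (0.6 equiv), 4 Å MS, CH2Cl2, −20 °C
Reagents that add atoms: tert-butyl hydroperoxide, CC(C)(C)OO
Why: Sharpless kinetic resolution: with the L-(+)-tartrate the (R)-carbinol is epoxidised much faster and on the face that gives the erythro epoxy alcohol, so the catalyst sets both centres as (1S,2R) and the (S)-carbinol is left behind.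

Step 10
Reactants: 12 (S)-[3,4-bis(benzyloxy)phenyl][(R)-oxiran-2-yl]methanol
Product: 13 (R)-2-[(S)-[3,4-bis(benzyloxy)phenyl](triethylsilyloxy)methyl]oxirane
Conditions: Et3SiCl, imidazole, DMF, 0 °C
Reagents that add atoms: chlorotriethylsilane, CC[Si](Cl)(CC)CC
Why: Silylation with an amine base forms no alkoxide and so avoids Payne rearrangement of the epoxy alcohol.

Step 11
Reactants: 13 (R)-2-[(S)-[3,4-bis(benzyloxy)phenyl](triethylsilyloxy)methyl]oxirane
Product: 14 (1S,2R)-1-[3,4-bis(benzyloxy)phenyl]-1-(triethylsilyloxy)-5-(trimethylsilyl)pent-4-yn-2-ol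
Conditions: Me3SiC≡CH, n-BuLi, THF, −78 °C; BF3·OEt2; then 13, −78 °C
Reagents that add atoms: ethynyltrimethylsilane, C#C[Si](C)(C)C
Why: BF3-promoted SN2 opening of the terminal epoxide by the lithium acetylide at the CH2 carbon leaves both stereocentres untouched, and the cold quench prevents silyl migration.

Step 12
Reactants: 14 (1S,2R)-1-[3,4-bis(benzyloxy)phenyl]-1-(triethylsilyloxy)-5-(trimethylsilyl)pent-4-yn-2-ol
Product: 15 (1S,2R)-2-benzyloxy-1-[3,4-bis(benzyloxy)phenyl]-1-(triethylsilyloxy)-5-(trimethylsilyl)pent-4-yne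
Conditions: 2-benzyloxy-1-methylpyridinium triflate, MgO, PhCF3, 85 °C
Reagents that add atoms: 2-benzyloxy-1-methylpyridinium triflate, C[n+]1ccccc1OCc1ccccc1.[O-]S(=O)(=O)C(F)(F)F
Why: Neutral benzyl transfer from the benzyloxypyridinium salt etherifies the secondary alcohol without forming the alkoxide that would trigger 1,2-silyl migration.

Step 13
Reactants: 15 (1S,2R)-2-benzyloxy-1-[3,4-bis(benzyloxy)phenyl]-1-(triethylsilyloxy)-5-(trimethylsilyl)pent-4-yne
Product: 16 (1S,2R)-2-benzyloxy-1-[3,4-bis(benzyloxy)phenyl]-1-(triethylsilyloxy)pent-4-yne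
Conditions: K2CO3 (cat.), MeOH, rt
Reagents that add atoms: none
Why: Base-catalysed protodesilylation cleaves only the alkynyl C–Si bond; the secondary triethylsilyl ether is stable to carbonate in methanol.

Step 14
Reactants: 16 (1S,2R)-2-benzyloxy-1-[3,4-bis(benzyloxy)phenyl]-1-(triethylsilyloxy)pent-4-yne
Product: 19 (4R,5S)-4-benzyloxy-5-[3,4-bis(benzyloxy)phenyl]-5-(triethylsilyloxy)-1-(triisopropylsilyloxy)pent-1-yne, via lithium acetylide 17 (not isolated), via lithium ynolate 18 (not isolated)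
Conditions: n-BuLi, THF, −78 °C; t-BuOOLi (from t-BuOOH, LiN(SiMe3)2), −78 → 0 °C; i-Pr3SiOTf, −78 → 0 °C
Reagents that add atoms: tert-butyl hydroperoxide, CC(C)(C)OO; triisopropylsilyl triflate, CC(C)[Si](C(C)C)(C(C)C)OS(=O)(=O)C(F)(F)F
Why: Oxidation of a lithium acetylide by lithium tert-butyl peroxide gives the lithium ynolate, which is silylated on oxygen by the hindered silyl triflate to give the silyl ynol ether.

Step 15
Reactants: 9 3-benzyloxy-2-(8-bromo-penta-O-benzylepicatechin-4β-yl)cyclobut-2-en-1-one; 19 (4R,5S)-4-benzyloxy-5-[3,4-bis(benzyloxy)phenyl]-5-(triethylsilyloxy)-1-(triisopropylsilyloxy)pent-1-yne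
Product: 24 4-(8-bromo-penta-O-benzylepicatechin-4β-yl)-5-benzyloxy-2-[(2R,3S)-2-benzyloxy-3-[3,4-bis(benzyloxy)phenyl]-3-(triethylsilyloxy)propyl]-3-(triisopropylsilyloxy)phenol, via vinylketene 20 (not isolated), via vinylcyclobutenone adduct 21 (not isolated), via dienylketene 22 (not isolated), via cyclohexadienone 23 (not isolated)
Conditions: toluene, 80 → 110 °C, sealed tube, 19 in slight excess
Reagents that add atoms: none
Why: Heating opens the cyclobutenone by 4π electrocyclic cleavage to vinylketene 20; the electron-rich carbon of the silyl ynol ether (the one bearing the chain) attacks the ketene carbonyl carbon and the oxygen-bearing carbon bonds to the ketene α-carbon in a [2+2] cycloaddition to 21, which reopens to dienylketene 22. Ring A is then closed by thermal 6π electrocyclisation between the ketene carbon and the terminal methylene to dienone 23, which tautomerises to phenol 24. This is the known thermal benzannulation of cyclobutenones with heteroatom-substituted alkynes (Danheiser benzannulation), here run on a cyclobutenone whose C2 carries a flavan-4-yl group. No stereocentre is formed: the ketene carbon becomes C8a–OH, the alkyne carbons C4a and C5, and cyclobutenone C2, C3, C4 become C6, C7, C8, so the 4→6 connectivity follows from the mechanism. The one selectivity needed is the orientation of the [2+2] step, which the polarisation of the ynol ether (nucleophilic at the carbon remote from oxygen) against the electrophilic ketene carbon secures. The neutral, reagent-free conditions should leave the five existing stereocentres, the aryl bromide and both silyl ethers untouched.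

Step 16
Reactants: 24 benzannulation phenol (triethylsilyl ether)
Product: 25 4-(8-bromo-penta-O-benzylepicatechin-4β-yl)-5-benzyloxy-2-[(2R,3S)-2-benzyloxy-3-[3,4-bis(benzyloxy)phenyl]-3-hydroxypropyl]-3-(triisopropylsilyloxy)phenol
Conditions: HF·pyridine, pyridine, THF, 0 °C
Reagents that add atoms: none
Why: Buffered fluoride cleaves the alkyl triethylsilyl ether selectively over the doubly ortho-substituted aryl triisopropylsilyl ether, without ionising the electron-rich benzylic carbon.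

Step 17
Reactants: 25 phenol–benzylic alcohol
Product: 26 8-bromo-penta-O-benzylepicatechin-(4β→6)-[3,7,3′,4′-tetra-O-benzyl-5-O-triisopropylsilyl-epicatechin]
Conditions: PPh3, DIAD, THF (dilute), 0 °C → rt
Reagents that add atoms: none
Why: Intramolecular Mitsunobu etherification: the only free phenol (C8a–OH) displaces the activated benzylic oxygen in a 6-exo-tet closure with inversion (S to R at C2), giving the 2,3-cis (2R,3R) ring C.

Step 18
Reactants: 26 5-O-silyl lower dimer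
Product: 28 8-bromo-penta-O-benzylepicatechin-(4β→6)-penta-O-benzylepicatechin (bromine on the upper unit), via ammonium phenoxide 27 (not isolated)
Conditions: n-Bu4NF, BnBr, THF, 0 °C → rt
Reagents that add atoms: benzyl bromide, BrCc1ccccc1
Why: Fluoride desilylation releases a naked tetrabutylammonium phenoxide that undergoes Williamson benzylation in the same flask.

Step 19
Reactants: 29 (+)-epicatechin
Product: 30 5,7,3′,4′-tetra-O-benzyl-(+)-epicatechin
Conditions: BnBr, K2CO3, DMF, 0 °C → rt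
Reagents that add atoms: benzyl bromide, BrCc1ccccc1
Why: Williamson etherification of the four phenols, as in step 1.

Step 20
Reactants: 30 5,7,3′,4′-tetra-O-benzyl-(+)-epicatechin
Product: 31 3,5,7,3′,4′-penta-O-benzyl-(+)-epicatechin
Conditions: NaH, BnBr, DMF, 0 °C → rt
Reagents that add atoms: benzyl bromide, BrCc1ccccc1
Why: Williamson benzylation of the 3-alkoxide, as in step 2.

Step 21
Reactants: 31 3,5,7,3′,4′-penta-O-benzyl-(+)-epicatechin
Product: 32 8-iodo-penta-O-benzyl-(+)-epicatechin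
Conditions: NIS, CH2Cl2, −20 → 0 °C
Reagents that add atoms: N-iodosuccinimide, O=C1CCC(=O)N1I
Why: Electrophilic aromatic iodination at C8, the less hindered activated position, installs a cap that can be removed later.

Step 22
Reactants: 32 8-iodo-penta-O-benzyl-(+)-epicatechin
Product: 33 6-bromo-8-iodo-penta-O-benzyl-(+)-epicatechin
Conditions: NBS, CH2Cl2, −40 → 0 °C
Reagents that add atoms: N-bromosuccinimide, O=C1CCC(=O)N1Br
Why: Electrophilic aromatic bromination at C6, the only unsubstituted position left on the activated ring A.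

Step 23
Reactants: 33 6-bromo-8-iodo-penta-O-benzyl-(+)-epicatechin
Product: 35 6-bromo-penta-O-benzyl-(+)-epicatechin, via arylmagnesium chloride 34 (not isolated)
Conditions: i-PrMgCl·LiCl, THF, −20 → 0 °C; then MeOH
Reagents that add atoms: none
Why: Halogen–magnesium exchange is far faster for the C–I than for the C–Br bond, so protonation of the C8 Grignard removes only the iodine cap.

Step 24
Reactants: 35 6-bromo-penta-O-benzyl-(+)-epicatechin
Product: 36 6-bromo-penta-O-benzyl-(+)-epicatechin-4α-ol (4-OH trans to the 3-benzyloxy group)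
Conditions: DDQ, CH2Cl2–H2O, rt
Reagents that add atoms: water, O
Why: DDQ benzylic oxidation at C4 with water capture, as in step 3.

Step 25
Reactants: 36 6-bromo-penta-O-benzyl-(+)-epicatechin-4α-ol
Product: 37 (2S,3R)-6-bromo-3,5,7-tris(benzyloxy)-2-[3,4-bis(benzyloxy)phenyl]chroman-4-one (2,3-cis)
Conditions: (n-Pr)4N[RuO4] (cat.), NMO, 4 Å MS, CH2Cl2, rt
Reagents that add atoms: none
Why: Ley–Griffith oxidation under neutral conditions, as in step 4.

Step 26
Reactants: 28 lower dimer bromide; 37 (2S,3R)-6-bromo-pentakis(benzyloxy)flavan-4-one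
Product: 39 [6-bromo-4-hydroxy-penta-O-benzyl-ent-epicatechin]-(4→8)-penta-O-benzylepicatechin-(4β→6)-penta-O-benzylepicatechin (tertiary OH cis to the 3-benzyloxy group), via aryllithium 38 (not isolated)
Conditions: t-BuLi (2 equiv), THF, −78 °C; then 37, −78 → −40 °C
Reagents that add atoms: none
Why: Bromine–lithium exchange at C8 of the upper unit and 1,2-addition of the aryllithium to the ketone, expected anti to the C3 benzyloxy group; the electron-rich C6 bromide of 37 does not exchange with an aryllithium at this temperature.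

Step 27
Reactants: 39 trimer tertiary carbinol
Product: 40 6-bromo-penta-O-benzyl-ent-epicatechin-(4β→8)-penta-O-benzylepicatechin-(4β→6)-penta-O-benzylepicatechin (3,4-cis in the top unit)
Conditions: n-Bu3SnH, CF3CO2H, CH2Cl2, 0 °C
Reagents that add atoms: none
Why: Ionic deoxygenation: acid ionises the doubly benzylic tertiary alcohol and the tin hydride delivers hydride to the cation anti to the C3 benzyloxy group, so the aryl group ends cis to the C3 oxygen.

Step 28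
Reactants: 40 trimer bromide; 5 (2R,3S)-pentakis(benzyloxy)flavan-4-one
Product: 42 eicosa-O-benzyl tetramer with a 4-hydroxy group on the top unit (tertiary OH cis to the 3-benzyloxy group), via aryllithium 41 (not isolated)
Conditions: t-BuLi (2 equiv), THF, −78 °C; then 5, −78 → −40 °C
Reagents that add atoms: none
Why: Bromine–lithium exchange at C6 of the top unit (the only halogen left) and 1,2-addition of the aryllithium to the ketone; the carbinol configuration is erased in step 29.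

Step 29
Reactants: 42 tetramer tertiary carbinol
Product: 43 eicosa-O-benzyl derivative of the target
Conditions: n-Bu3SnH, CF3CO2H, CH2Cl2, 0 °C
Reagents that add atoms: none
Why: Ionic deoxygenation as in step 27; hydride enters anti to the C3 benzyloxy group of unit 1 and leaves the unit 2 aryl group cis to it (4α).

Step 30
Reactants: 43 eicosa-O-benzyl tetramer
Product: 44 target
Conditions: H2, Pd(OH)2/C, THF–MeOH–H2O, rt
Reagents that add atoms: none
Why: Catalytic hydrogenolysis cleaves all twenty benzyl ethers under neutral conditions that leave the acid-sensitive interflavan bonds and every stereocentre intact.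

Compound list
1 | (−)-epicatechin, (2R,3R) | Oc1cc(O)c2c(c1)O[C@H](c1ccc(O)c(O)c1)[C@H](O)C2 | starting material
2 | 5,7,3′,4′-tetra-O-benzyl-(−)-epicatechin | c9ccccc9COc1cc(OCc9ccccc9)c2c(c1)O[C@H](c8ccc(OCc9ccccc9)c(OCc9ccccc9)c8)[C@H](O)C2 | intermediate
3 | 3,5,7,3′,4′-penta-O-benzyl-(−)-epicatechin | c9ccccc9COc1cc(OCc9ccccc9)c2c(c1)O[C@H](c8ccc(OCc9ccccc9)c(OCc9ccccc9)c8)[C@H](OCc9ccccc9)C2 | intermediate
4 | penta-O-benzylepicatechin-4β-ol | c9ccccc9COc1cc(OCc9ccccc9)c2c(c1)O[C@H](c8ccc(OCc9ccccc9)c(OCc9ccccc9)c8)[C@H](OCc9ccccc9)[C@H]2O | intermediate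
5 | (2R,3S)-3,5,7-tris(benzyloxy)-2-[3,4-bis(benzyloxy)phenyl]chroman-4-one | c9ccccc9COc1cc(OCc9ccccc9)c2c(c1)O[C@H](c8ccc(OCc9ccccc9)c(OCc9ccccc9)c8)[C@H](OCc9ccccc9)C2=O | intermediate
6 | 8-bromo-penta-O-benzylepicatechin-4β-ol | c9ccccc9COc1cc(OCc9ccccc9)c2c(c1Br)O[C@H](c8ccc(OCc9ccccc9)c(OCc9ccccc9)c8)[C@H](OCc9ccccc9)[C@H]2O | intermediate
7 | cyclobutane-1,3-dione | O=C1CC(=O)C1 | starting material
8 | 2-(8-bromo-penta-O-benzylepicatechin-4β-yl)-3-hydroxycyclobut-2-en-1-one | c9ccccc9COc1cc(OCc9ccccc9)c2c(c1Br)O[C@H](c8ccc(OCc9ccccc9)c(OCc9ccccc9)c8)[C@H](OCc9ccccc9)[C@H]2C1=C(O)CC1=O | intermediate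
9 | 3-benzyloxy-2-(8-bromo-penta-O-benzylepicatechin-4β-yl)cyclobut-2-en-1-one | c9ccccc9COc1cc(OCc9ccccc9)c2c(c1Br)O[C@H](c8ccc(OCc9ccccc9)c(OCc9ccccc9)c8)[C@H](OCc9ccccc9)[C@H]2C1=C(OCc9ccccc9)CC1=O | intermediate
10 | 3,4-bis(benzyloxy)benzaldehyde | O=Cc1ccc(OCc9ccccc9)c(OCc9ccccc9)c1 | starting material
11 | rac-1-[3,4-bis(benzyloxy)phenyl]prop-2-en-1-ol | C=CC(O)c1ccc(OCc9ccccc9)c(OCc9ccccc9)c1 | intermediate
12 | (S)-[3,4-bis(benzyloxy)phenyl][(R)-oxiran-2-yl]methanol | C1O[C@H]1[C@H](c8ccc(OCc9ccccc9)c(OCc9ccccc9)c8)O | intermediate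
13 | (R)-2-[(S)-[3,4-bis(benzyloxy)phenyl](triethylsilyloxy)methyl]oxirane | C1O[C@H]1[C@H](c8ccc(OCc9ccccc9)c(OCc9ccccc9)c8)O[Si](CC)(CC)CC | intermediate
14 | (1S,2R)-1-[3,4-bis(benzyloxy)phenyl]-1-(triethylsilyloxy)-5-(trimethylsilyl)pent-4-yn-2-ol | C[Si](C)(C)C#CC[C@@H](O)[C@H](c8ccc(OCc9ccccc9)c(OCc9ccccc9)c8)O[Si](CC)(CC)CC | intermediate
15 | (1S,2R)-2-benzyloxy-1-[3,4-bis(benzyloxy)phenyl]-1-(triethylsilyloxy)-5-(trimethylsilyl)pent-4-yne | C[Si](C)(C)C#CC[C@@H](OCc9ccccc9)[C@H](c8ccc(OCc9ccccc9)c(OCc9ccccc9)c8)O[Si](CC)(CC)CC | intermediate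
16 | (1S,2R)-2-benzyloxy-1-[3,4-bis(benzyloxy)phenyl]-1-(triethylsilyloxy)pent-4-yne | C#CC[C@@H](OCc9ccccc9)[C@H](c8ccc(OCc9ccccc9)c(OCc9ccccc9)c8)O[Si](CC)(CC)CC | intermediate
17 | lithium acetylide of 16 (not isolated) | [Li]C#CC[C@@H](OCc9ccccc9)[C@H](c8ccc(OCc9ccccc9)c(OCc9ccccc9)c8)O[Si](CC)(CC)CC | intermediate
18 | lithium ynolate from 17 (not isolated) | [Li]OC#CC[C@@H](OCc9ccccc9)[C@H](c8ccc(OCc9ccccc9)c(OCc9ccccc9)c8)O[Si](CC)(CC)CC | intermediate
19 | (4R,5S)-4-benzyloxy-5-[3,4-bis(benzyloxy)phenyl]-5-(triethylsilyloxy)-1-(triisopropylsilyloxy)pent-1-yne | CC(C)[Si](C(C)C)(C(C)C)OC#CC[C@@H](OCc9ccccc9)[C@H](c8ccc(OCc9ccccc9)c(OCc9ccccc9)c8)O[Si](CC)(CC)CC | intermediate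
20 | vinylketene from ring opening of 9 (not isolated) | c9ccccc9COc1cc(OCc9ccccc9)c2c(c1Br)O[C@H](c8ccc(OCc9ccccc9)c(OCc9ccccc9)c8)[C@H](OCc9ccccc9)[C@H]2C(=C=O)C(OCc9ccccc9)=C | intermediate
21 | 4-flavanyl-4-(1-benzyloxyvinyl)-3-silyloxy-2-alkylcyclobutenone adduct, quaternary ring carbon unassigned (not isolated) | c9ccccc9COc1cc(OCc9ccccc9)c2c(c1Br)O[C@H](c8ccc(OCc9ccccc9)c(OCc9ccccc9)c8)[C@H](OCc9ccccc9)[C@H]2C3(C(OCc9ccccc9)=C)C(=O)C(C[C@@H](OCc9ccccc9)[C@H](c8ccc(OCc9ccccc9)c(OCc9ccccc9)c8)O[Si](CC)(CC)CC)=C3O[Si](C(C)C)(C(C)C)C(C)C | intermediate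
22 | dienylketene, vinyl group cis to the ketene carbon (not isolated) | c9ccccc9COc1cc(OCc9ccccc9)c2c(c1Br)O[C@H](c8ccc(OCc9ccccc9)c(OCc9ccccc9)c8)[C@H](OCc9ccccc9)[C@H]2/C(C(OCc9ccccc9)=C)=C(/C(C[C@@H](OCc9ccccc9)[C@H](c8ccc(OCc9ccccc9)c(OCc9ccccc9)c8)O[Si](CC)(CC)CC)=C=O)O[Si](C(C)C)(C(C)C)C(C)C | intermediate
23 | cyclohexa-2,4-dienone tautomer of 24 (not isolated) | c9ccccc9COc1cc(OCc9ccccc9)c2c(c1Br)O[C@H](c8ccc(OCc9ccccc9)c(OCc9ccccc9)c8)[C@H](OCc9ccccc9)[C@H]2C3=C(OCc9ccccc9)CC(=O)C(C[C@@H](OCc9ccccc9)[C@H](c8ccc(OCc9ccccc9)c(OCc9ccccc9)c8)O[Si](CC)(CC)CC)=C3O[Si](C(C)C)(C(C)C)C(C)C | intermediate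
24 | 4-(8-bromo-penta-O-benzylepicatechin-4β-yl)-5-benzyloxy-2-[(2R,3S)-2-benzyloxy-3-[3,4-bis(benzyloxy)phenyl]-3-(triethylsilyloxy)propyl]-3-(triisopropylsilyloxy)phenol | c9ccccc9COc1cc(OCc9ccccc9)c2c(c1Br)O[C@H](c8ccc(OCc9ccccc9)c(OCc9ccccc9)c8)[C@H](OCc9ccccc9)[C@H]2c3c(OCc9ccccc9)cc(O)c(c3O[Si](C(C)C)(C(C)C)C(C)C)C[C@@H](OCc9ccccc9)[C@H](c8ccc(OCc9ccccc9)c(OCc9ccccc9)c8)O[Si](CC)(CC)CC | intermediate
25 | the same phenol with the benzylic 3-hydroxypropyl chain free | c9ccccc9COc1cc(OCc9ccccc9)c2c(c1Br)O[C@H](c8ccc(OCc9ccccc9)c(OCc9ccccc9)c8)[C@H](OCc9ccccc9)[C@H]2c3c(OCc9ccccc9)cc(O)c(c3O[Si](C(C)C)(C(C)C)C(C)C)C[C@@H](OCc9ccccc9)[C@H](c8ccc(OCc9ccccc9)c(OCc9ccccc9)c8)O | intermediate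
26 | 8-bromo-penta-O-benzylepicatechin-(4β→6)-[3,7,3′,4′-tetra-O-benzyl-5-O-triisopropylsilyl-epicatechin] | c9ccccc9COc1cc(OCc9ccccc9)c2c(c1Br)O[C@H](c8ccc(OCc9ccccc9)c(OCc9ccccc9)c8)[C@H](OCc9ccccc9)[C@H]2c3c(OCc9ccccc9)cc4c(c3O[Si](C(C)C)(C(C)C)C(C)C)C[C@@H](OCc9ccccc9)[C@@H](c8ccc(OCc9ccccc9)c(OCc9ccccc9)c8)O4 | intermediate
27 | tetrabutylammonium 5-phenoxide of the lower unit (not isolated) | c9ccccc9COc1cc(OCc9ccccc9)c2c(c1Br)O[C@H](c8ccc(OCc9ccccc9)c(OCc9ccccc9)c8)[C@H](OCc9ccccc9)[C@H]2c3c(OCc9ccccc9)cc4c(c3[O-])C[C@@H](OCc9ccccc9)[C@@H](c8ccc(OCc9ccccc9)c(OCc9ccccc9)c8)O4.CCCC[N+](CCCC)(CCCC)CCCC | intermediate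
28 | 8-bromo-penta-O-benzylepicatechin-(4β→6)-penta-O-benzylepicatechin | c9ccccc9COc1cc(OCc9ccccc9)c2c(c1Br)O[C@H](c8ccc(OCc9ccccc9)c(OCc9ccccc9)c8)[C@H](OCc9ccccc9)[C@H]2c3c(OCc9ccccc9)cc4c(c3OCc9ccccc9)C[C@@H](OCc9ccccc9)[C@@H](c8ccc(OCc9ccccc9)c(OCc9ccccc9)c8)O4 | intermediate
29 | (+)-epicatechin (ent-epicatechin), (2S,3S) | Oc1cc(O)c2c(c1)O[C@@H](c1ccc(O)c(O)c1)[C@@H](O)C2 | starting material
30 | 5,7,3′,4′-tetra-O-benzyl-(+)-epicatechin | c9ccccc9COc1cc(OCc9ccccc9)c2c(c1)O[C@@H](c8ccc(OCc9ccccc9)c(OCc9ccccc9)c8)[C@@H](O)C2 | intermediate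
31 | 3,5,7,3′,4′-penta-O-benzyl-(+)-epicatechin | c9ccccc9COc1cc(OCc9ccccc9)c2c(c1)O[C@@H](c8ccc(OCc9ccccc9)c(OCc9ccccc9)c8)[C@@H](OCc9ccccc9)C2 | intermediate
32 | 8-iodo-penta-O-benzyl-(+)-epicatechin | c9ccccc9COc1cc(OCc9ccccc9)c2c(c1I)O[C@@H](c8ccc(OCc9ccccc9)c(OCc9ccccc9)c8)[C@@H](OCc9ccccc9)C2 | intermediate
33 | 6-bromo-8-iodo-penta-O-benzyl-(+)-epicatechin | c9ccccc9COc1c(Br)c(OCc9ccccc9)c2c(c1I)O[C@@H](c8ccc(OCc9ccccc9)c(OCc9ccccc9)c8)[C@@H](OCc9ccccc9)C2 | intermediate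
34 | C8 arylmagnesium chloride from 33 (not isolated) | c9ccccc9COc1c(Br)c(OCc9ccccc9)c2c(c1[Mg]Cl)O[C@@H](c8ccc(OCc9ccccc9)c(OCc9ccccc9)c8)[C@@H](OCc9ccccc9)C2 | intermediate
35 | 6-bromo-penta-O-benzyl-(+)-epicatechin | c9ccccc9COc1c(Br)c(OCc9ccccc9)c2c(c1)O[C@@H](c8ccc(OCc9ccccc9)c(OCc9ccccc9)c8)[C@@H](OCc9ccccc9)C2 | intermediate
36 | 6-bromo-penta-O-benzyl-(+)-epicatechin-4α-ol | c9ccccc9COc1c(Br)c(OCc9ccccc9)c2c(c1)O[C@@H](c8ccc(OCc9ccccc9)c(OCc9ccccc9)c8)[C@@H](OCc9ccccc9)[C@@H]2O | intermediate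
37 | (2S,3R)-6-bromo-3,5,7-tris(benzyloxy)-2-[3,4-bis(benzyloxy)phenyl]chroman-4-one | c9ccccc9COc1c(Br)c(OCc9ccccc9)c2c(c1)O[C@@H](c8ccc(OCc9ccccc9)c(OCc9ccccc9)c8)[C@@H](OCc9ccccc9)C2=O | intermediate
38 | C8 aryllithium from 28 (not isolated) | c9ccccc9COc1cc(OCc9ccccc9)c2c(c1[Li])O[C@H](c8ccc(OCc9ccccc9)c(OCc9ccccc9)c8)[C@H](OCc9ccccc9)[C@H]2c3c(OCc9ccccc9)cc4c(c3OCc9ccccc9)C[C@@H](OCc9ccccc9)[C@@H](c8ccc(OCc9ccccc9)c(OCc9ccccc9)c8)O4 | intermediate
39 | trimer tertiary carbinol (OH at C4 of the 6-bromo ent-epicatechin unit, cis to its 3-benzyloxy group) | Brc1c(OCc9ccccc9)cc2c(c1OCc9ccccc9)[C@](c3c(OCc9ccccc9)cc(OCc9ccccc9)c4c3O[C@H](c8ccc(OCc9ccccc9)c(OCc9ccccc9)c8)[C@H](OCc9ccccc9)[C@H]4c5c(OCc9ccccc9)cc6c(c5OCc9ccccc9)C[C@@H](OCc9ccccc9)[C@@H](c8ccc(OCc9ccccc9)c(OCc9ccccc9)c8)O6)(O)[C@H](OCc9ccccc9)[C@H](c8ccc(OCc9ccccc9)c(OCc9ccccc9)c8)O2 | intermediate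
40 | 6-bromo-penta-O-benzyl-ent-epicatechin-(4β→8)-penta-O-benzylepicatechin-(4β→6)-penta-O-benzylepicatechin | Brc1c(OCc9ccccc9)cc2c(c1OCc9ccccc9)[C@H](c3c(OCc9ccccc9)cc(OCc9ccccc9)c4c3O[C@H](c8ccc(OCc9ccccc9)c(OCc9ccccc9)c8)[C@H](OCc9ccccc9)[C@H]4c5c(OCc9ccccc9)cc6c(c5OCc9ccccc9)C[C@@H](OCc9ccccc9)[C@@H](c8ccc(OCc9ccccc9)c(OCc9ccccc9)c8)O6)[C@H](OCc9ccccc9)[C@H](c8ccc(OCc9ccccc9)c(OCc9ccccc9)c8)O2 | intermediate
41 | C6 aryllithium from 40 (not isolated) | [Li]c1c(OCc9ccccc9)cc2c(c1OCc9ccccc9)[C@H](c3c(OCc9ccccc9)cc(OCc9ccccc9)c4c3O[C@H](c8ccc(OCc9ccccc9)c(OCc9ccccc9)c8)[C@H](OCc9ccccc9)[C@H]4c5c(OCc9ccccc9)cc6c(c5OCc9ccccc9)C[C@@H](OCc9ccccc9)[C@@H](c8ccc(OCc9ccccc9)c(OCc9ccccc9)c8)O6)[C@H](OCc9ccccc9)[C@H](c8ccc(OCc9ccccc9)c(OCc9ccccc9)c8)O2 | intermediate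
42 | tetramer tertiary carbinol (OH at C4 of unit 1, cis to its 3-benzyloxy group) | c9ccccc9COc1cc(OCc9ccccc9)c2c(c1)O[C@H](c8ccc(OCc9ccccc9)c(OCc9ccccc9)c8)[C@H](OCc9ccccc9)[C@@]2(O)c1c(OCc9ccccc9)cc2c(c1OCc9ccccc9)[C@H](c3c(OCc9ccccc9)cc(OCc9ccccc9)c4c3O[C@H](c8ccc(OCc9ccccc9)c(OCc9ccccc9)c8)[C@H](OCc9ccccc9)[C@H]4c5c(OCc9ccccc9)cc6c(c5OCc9ccccc9)C[C@@H](OCc9ccccc9)[C@@H](c8ccc(OCc9ccccc9)c(OCc9ccccc9)c8)O6)[C@H](OCc9ccccc9)[C@H](c8ccc(OCc9ccccc9)c(OCc9ccccc9)c8)O2 | intermediate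
43 | eicosa-O-benzyl derivative of the target | c9ccccc9COc1cc(OCc9ccccc9)c2c(c1)O[C@H](c8ccc(OCc9ccccc9)c(OCc9ccccc9)c8)[C@H](OCc9ccccc9)[C@@H]2c1c(OCc9ccccc9)cc2c(c1OCc9ccccc9)[C@H](c3c(OCc9ccccc9)cc(OCc9ccccc9)c4c3O[C@H](c8ccc(OCc9ccccc9)c(OCc9ccccc9)c8)[C@H](OCc9ccccc9)[C@H]4c5c(OCc9ccccc9)cc6c(c5OCc9ccccc9)C[C@@H](OCc9ccccc9)[C@@H](c8ccc(OCc9ccccc9)c(OCc9ccccc9)c8)O6)[C@H](OCc9ccccc9)[C@H](c8ccc(OCc9ccccc9)c(OCc9ccccc9)c8)O2 | intermediate
44 | CNP0120618.3 | Oc1cc(O)c2c(c1)O[C@H](c1ccc(O)c(O)c1)[C@H](O)[C@@H]2c1c(O)cc2c(c1O)[C@H](c1c(O)cc(O)c3c1O[C@H](c1ccc(O)c(O)c1)[C@H](O)[C@H]3c1c(O)cc3c(c1O)C[C@@H](O)[C@@H](c1ccc(O)c(O)c1)O3)[C@H](O)[C@H](c1ccc(O)c(O)c1)O2 | target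

Total step count: 30. Longest linear sequence: 16 steps (steps 8–18, then 26–30, from aldehyde 10).

Steps most likely to fail

Step 15. The [2+2] step has to build a quaternary carbon beside the bulky flavanyl group. It may be outrun by dimerisation of the vinylketene or by acylation of the product phenol by the ketene, and the ynol ether may be lost before it reacts. The fallback sets out from 3 and 6 and makes the unit 3–unit 4 bond by a halogen-capped Friedel–Crafts coupling. Compound 3 is iodinated at C8 (NIS, CH2Cl2) to 8-iodo-penta-O-benzyl-(−)-epicatechin F1. The 4-ol 6 is ionised with Me3SiOTf (cat.) in CH2Cl2 at low temperature in the presence of excess F1; the capped C8 forces attack through C6, anti to the C3 benzyloxy group of the cation, and gives the doubly halogenated dimer 8-bromo-penta-O-benzylepicatechin-(4β→6)-8-iodo-penta-O-benzylepicatechin F2. Selective iodine–magnesium exchange (i-PrMgCl·LiCl, THF, −20 °C) to the lower-unit arylmagnesium chloride F3 and protonation with methanol remove the cap. The route is rejoined at 28.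

Step 28. The hindered aryllithium of a trimer may act as a base (enolisation of ketone 5, then ring opening of the enolate) or be protonated before it adds, so the tertiary carbinol may not form. The fallback sets out from 35 and 5 and makes this cis union between two monomers first. Bromide 35 is exchanged with t-BuLi to 6-lithio-penta-O-benzyl-(+)-epicatechin F4, which adds to 5 to give the dimer carbinol F5. n-Bu3SnH/CF3CO2H then gives penta-O-benzylepicatechin-(4α→6)-penta-O-benzyl-ent-epicatechin F6. DDQ in wet CH2Cl2 oxidises C4 of its lower unit to the 4-ol F7, and (n-Pr)4N[RuO4]/NMO gives the dimer ketone F8. Aryllithium 38 (from 28, as in step 26) is added to F8 to give the tetramer carbinol F9, with the hydroxyl at C4 of unit 2. n-Bu3SnH/CF3CO2H reduces it with hydride anti to the C3 benzyloxy group, and the route is rejoined at 43.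

Step 6. Capture of the C4 cation by the dione enol may stop at O-alkylation, the acid-sensitive dione may decompose, or the cation may be consumed through C6 of a second molecule of 6. The fallback sets out from 6 and 7 and alkylates a preformed vinylogous ester instead of the free dione. Compound 7 is O-benzylated (BnOH, PPh3, DIAD, as in step 7) to 3-(benzyloxy)cyclobut-2-en-1-one F10. Its C2 (the enol ether β-carbon) captures the cation generated from 6 with Me3SiOTf (cat.) in CH2Cl2, and loss of a proton gives 9 directly, where the route is rejoined.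

Further compounds
F1 | step 15 | 8-iodo-3,5,7,3′,4′-penta-O-benzyl-(−)-epicatechin | c9ccccc9COc1cc(OCc9ccccc9)c2c(c1I)O[C@H](c8ccc(OCc9ccccc9)c(OCc9ccccc9)c8)[C@H](OCc9ccccc9)C2
F2 | step 15 | 8-bromo-penta-O-benzylepicatechin-(4β→6)-8-iodo-penta-O-benzylepicatechin | c9ccccc9COc1cc(OCc9ccccc9)c2c(c1Br)O[C@H](c8ccc(OCc9ccccc9)c(OCc9ccccc9)c8)[C@H](OCc9ccccc9)[C@H]2c3c(OCc9ccccc9)c(I)c4c(c3OCc9ccccc9)C[C@@H](OCc9ccccc9)[C@@H](c8ccc(OCc9ccccc9)c(OCc9ccccc9)c8)O4
F3 | step 15 | lower-unit C8 arylmagnesium chloride from F2 | c9ccccc9COc1cc(OCc9ccccc9)c2c(c1Br)O[C@H](c8ccc(OCc9ccccc9)c(OCc9ccccc9)c8)[C@H](OCc9ccccc9)[C@H]2c3c(OCc9ccccc9)c([Mg]Cl)c4c(c3OCc9ccccc9)C[C@@H](OCc9ccccc9)[C@@H](c8ccc(OCc9ccccc9)c(OCc9ccccc9)c8)O4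
F4 | step 28 | 6-lithio-penta-O-benzyl-(+)-epicatechin | c9ccccc9COc1c([Li])c(OCc9ccccc9)c2c(c1)O[C@@H](c8ccc(OCc9ccccc9)c(OCc9ccccc9)c8)[C@@H](OCc9ccccc9)C2
F5 | step 28 | [4-hydroxy-penta-O-benzylepicatechin]-(4→6)-penta-O-benzyl-ent-epicatechin (tertiary OH cis to the 3-benzyloxy group) | c9ccccc9COc1cc(OCc9ccccc9)c2c(c1)O[C@H](c8ccc(OCc9ccccc9)c(OCc9ccccc9)c8)[C@H](OCc9ccccc9)[C@@]2(O)c1c(OCc9ccccc9)cc2c(c1OCc9ccccc9)C[C@H](OCc9ccccc9)[C@H](c8ccc(OCc9ccccc9)c(OCc9ccccc9)c8)O2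
F6 | step 28 | penta-O-benzylepicatechin-(4α→6)-penta-O-benzyl-ent-epicatechin | c9ccccc9COc1cc(OCc9ccccc9)c2c(c1)O[C@H](c8ccc(OCc9ccccc9)c(OCc9ccccc9)c8)[C@H](OCc9ccccc9)[C@@H]2c1c(OCc9ccccc9)cc2c(c1OCc9ccccc9)C[C@H](OCc9ccccc9)[C@H](c8ccc(OCc9ccccc9)c(OCc9ccccc9)c8)O2
F7 | step 28 | 4-hydroxy derivative of F6 at the lower unit (OH trans to the 3-benzyloxy group) | c9ccccc9COc1cc(OCc9ccccc9)c2c(c1)O[C@H](c8ccc(OCc9ccccc9)c(OCc9ccccc9)c8)[C@H](OCc9ccccc9)[C@@H]2c1c(OCc9ccccc9)cc2c(c1OCc9ccccc9)[C@@H](O)[C@H](OCc9ccccc9)[C@H](c8ccc(OCc9ccccc9)c(OCc9ccccc9)c8)O2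
F8 | step 28 | 4-oxo derivative of F6 at the lower unit (dimer ketone) | c9ccccc9COc1cc(OCc9ccccc9)c2c(c1)O[C@H](c8ccc(OCc9ccccc9)c(OCc9ccccc9)c8)[C@H](OCc9ccccc9)[C@@H]2c1c(OCc9ccccc9)cc2c(c1OCc9ccccc9)C(=O)[C@H](OCc9ccccc9)[C@H](c8ccc(OCc9ccccc9)c(OCc9ccccc9)c8)O2
F9 | step 28 | tetramer tertiary carbinol with the hydroxyl at C4 of unit 2 (cis to its 3-benzyloxy group) | c9ccccc9COc1cc(OCc9ccccc9)c2c(c1)O[C@H](c8ccc(OCc9ccccc9)c(OCc9ccccc9)c8)[C@H](OCc9ccccc9)[C@@H]2c1c(OCc9ccccc9)cc2c(c1OCc9ccccc9)[C@](c3c(OCc9ccccc9)cc(OCc9ccccc9)c4c3O[C@H](c8ccc(OCc9ccccc9)c(OCc9ccccc9)c8)[C@H](OCc9ccccc9)[C@H]4c5c(OCc9ccccc9)cc6c(c5OCc9ccccc9)C[C@@H](OCc9ccccc9)[C@@H](c8ccc(OCc9ccccc9)c(OCc9ccccc9)c8)O6)(O)[C@H](OCc9ccccc9)[C@H](c8ccc(OCc9ccccc9)c(OCc9ccccc9)c8)O2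
F10 | step 6 | 3-(benzyloxy)cyclobut-2-en-1-one | O=C1CC(OCc9ccccc9)=C1
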